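- After 12 d you want to know how much free monomer has gone into chains, and one ledger of the charged pre-initiator gives a first answer.

| setting | elm | birch | west | north-west | east | north | north-east |
|---|---|---|---|---|---|---|---|
| free monomer | 1.3 M | 1.3 M | 1.3 M | 1.3 M | 1.3 M | 1.3 M | 1.3 M |
| pre-initiator | 3.8 mM | 320 mM | 5.0 mM | 15 mM | 40 mM | 120 mM | 400 mM |
| impurity | 18 mM | 18 mM | 18 mM | 18 mM | 18 mM | 18 mM | 18 mM |
| remark | run made earlier | run made earlier |  |  |  |  |  |
| time |  |  | 12 d | 12 d | 12 d | 12 d | 12 d |

- elm (time / d: monomer in chains / %): 0.625: 1.5; 1.04: 0; 1.67: 1.6; 2.50: 0; 4.00: 1.5; 6.00: 1.3; 8.00: 0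
- birch (time / d: monomer in chains / %): 0.417: 1.3; 1.25: 14.8; 2.50: 42.0; 4.00: 70.3; 5.00: 79.9; 6.00: 90.7; 8.00: 96.0

(each reading ± 1 percentage point)

- steps under discussion: free monomer + initiator -> living end + monomer in chains; free monomer + living end -> monomer in chains + living end; pre-initiator <-> initiator; initiator + impurity -> spent initiator
- "hardly changes" means that all values lie within two and a half points (for a concentration: within two and a half percent of the largest)

1. amount of monomer in chains at the end, in percent of the free monomer charged for west, north-west, east, north, north-east, in this order
2. the course of these numbers from the first flask to the last (rises, then falls / falls, then rises / hardly changes / falls all the way / rises all the way)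

- First entry: each flask holds 18 mM of impurity, and initiator that meets it becomes spent initiator, so I book each charge to impurity up to that amount.
- Elm fits this entry: its 3.8 mM charge is the limiting reagent, and its highest reading is 1.6 % against a scatter of 1 percentage point.
- Second entry: birch has 302 mM above the impurity, and I book this excess as the pool that feeds living ends.
- Late in birch, free monomer left goes from 29.7 % at 4.00 d to 4.00 % at 8.00 d. If you freeze c(living end) there, the loss is pseudo-first-order, and these readings give a rate of 0.501 d⁻¹.
- Dividing by the excess gives 1.92 × 10⁻⁵ L mol⁻¹ s⁻¹, the clock per mole: the first-order rate of monomer loss for each mole per litre of charge above the impurity.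
- My reckoning multiplies this clock by each excess and by the time, and reads the product as a first-order loss. That gives 35.5 % for east, 86.9 % for north and >99.9 % for north-east. West and north-west get no entry, since their charges lie below the impurity.
- The forecast gives 0.4 %, 1.2 %, 29 %, 82 % and 99.7 %, a course that rises all the way. Its words on the low end are “west and north-west should give almost nothing”, and its east and north figures lie below mine.

The flasks give 1.27 %, 5.97 %, 51.3 %, 92.5 % and 99.8 %, a course that rises all the way.

    free monomer + initiator → living end + monomer in chains (k = 1.78 × 10⁻⁶ L mol⁻¹ s⁻¹)
    free monomer + living end → monomer in chains + living end, rate k2*[living end]*[free monomer] (k = 1.09 × 10⁻⁴ L mol⁻¹ s⁻¹)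
    pre-initiator ⇌ initiator (K = 0.490, k = 2.50 × 10⁻⁴ s⁻¹)
    initiator + impurity → spent initiator (k = 0.00629 L mol⁻¹ s⁻¹)

In west, taking each step by itself at the charged concentrations, initiator has a half-life of 0.071 d against impurity and 3.5 d against free monomer, 49.3 times shorter. The west ledger ends with 0.00488 M of spent initiator beside 1.16 × 10⁻⁴ M of living end, where I had booked no living end. The clock per mole gives north-east 0.634 d⁻¹, close to the 0.639 d⁻¹ its free monomer shows between 6.00 d and 12.0 d. For north the clock gives 0.169 d⁻¹, and its free monomer falls at 0.283 d⁻¹ over the same days.

The data come from a simulation for substances that don't exist.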